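**Retrosynthetic overview**

1. The C8 hydroxyl is added last: target 30 comes from 7‑hydroxychroman 25 by MOM protection, lithiation at C8 (the only CH flanked by O1 and O7), borylation/oxidation and deprotection.
2. The strategy rests on one feature of the chroman: ring carbons C8a (oxygen‑bearing) and C8 (CH) correspond to a terminal ynol ether on the C2 tertiary oxygen O1, and C7, C4a, C5 and C6 correspond to a vinylketene whose α‑carbon C4a is already joined to O1 through C4–C3–C2.
3. Diazo enone 21 therefore gives both rings in one operation: first the dihydropyran ring (ketene–ynol ether [2+2]), then the benzene ring (four‑electron opening, six‑electron closure).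
4. 21 comes from enone 16, in which the ynol ether is carried as its robust 1,2‑dichlorovinyl ether and unveiled only two steps before the key step; 16 comes from aldehyde 13 and isopropenylmagnesium bromide.
5. The chain is built from (S)‑geranyllinalool 4 by hydroboration/B‑alkyl Suzuki coupling with vinyl bromide and a second hydroboration; the C2 stereocentre comes from Sharpless epoxidation of geranylgeraniol 1 and reductive opening of the epoxy iodide.

Key step: step 11

Remark: the all‑E isomer of geranylgeraniol is taken as the commercial material; the carbinol centre made in step 7 is carried as both epimers because step 8 removes it. Several CIP descriptors change along the route (R in 6–16 and 19, S elsewhere) only because substituent priorities change; the spatial arrangement at the quaternary carbon is the same throughout.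

**Route**

Step 1
Reactants: 1 (2E,6E,10E)-geranylgeraniol
Product: 2 {(2S,3S)-3-methyl-3-[(3E,7E)-4,8,12-trimethyltrideca-3,7,11-trienyl]oxiran-2-yl}methanol
Conditions: Ti(OiPr)4 (10 mol%), L-(+)-diethyl tartrate (12 mol%), t-BuOOH, 4 Å MS, CH2Cl2, −20 °C
Reagents that add atoms: tert-butyl hydroperoxide, CC(C)(C)OO
Why: Sharpless asymmetric epoxidation touches only the allylic alcohol olefin, and the L-(+)-tartrate ligand directs oxygen to the face that gives the (2S,3S)-epoxide, which fixes the future C2 centre and its oxygen O1.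

Step 2
Reactants: 2 the epoxy alcohol
Product: 4 (3S,6E,10E)-3,7,11,15-tetramethylhexadeca-1,6,10,14-tetraen-3-ol, via epoxy iodide 3 (not isolated)
Conditions: PPh3, I2, imidazole, THF, 0 °C; then Zn dust, EtOH, 60 °C
Reagents that add atoms: none
Why: Appel-type iodination of the primary alcohol followed by zinc-induced reductive β-elimination of the 2,3-epoxy iodide gives the transposed tertiary allylic alcohol without breaking the C–O bond at the stereocentre, so its configuration is retained.

Step 3
Reactants: 4 the tertiary vinyl carbinol; 5 vinyl bromide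
Product: 7 (5R,8E,12E)-5,9,13,17-tetramethyloctadeca-1,8,12,16-tetraen-5-ol, via alkylborane 6 (not isolated)
Conditions: 9-BBN (2.2 equiv), THF, 0 °C to rt; then 5, Pd(dppf)Cl2 (5 mol%), aq. K3PO4, DMF, 50 °C
Reagents that add atoms: vinyl bromide 5, C=CBr
Why: 9-BBN hydroborates only the monosubstituted vinyl group at its terminus, and B-alkyl Suzuki–Miyaura coupling of the primary alkylborane with vinyl bromide adds C4a and C7 as a terminal alkene.

Step 4
Reactants: 7 the tertiary alcohol; 8 trichloroethylene
Product: 10 (5R,8E,12E)-5-{[(E)-1,2-dichloroethenyl]oxy}-5,9,13,17-tetramethyloctadeca-1,8,12,16-tetraene, via potassium alkoxide 9 (not isolated)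
Conditions: KH, THF, 0 °C to rt; then Cl2C=CHCl, −50 °C to rt
Reagents that add atoms: trichloroethylene 8, ClC=C(Cl)Cl
Why: the potassium alkoxide adds to dichloroacetylene generated in situ from trichloroethylene (addition–elimination giving the 1,2-dichlorovinyl ether), which places the two future arene carbons C8a and C8 on O1 in a masked form that tolerates the following steps; the stereocentre is not involved.

Step 5
Reactants: 10 the dichlorovinyl ether
Product: 12 (5R,8E,12E)-5-{[(E)-1,2-dichloroethenyl]oxy}-5,9,13,17-tetramethyloctadeca-8,12,16-trien-1-ol, via alkylborane 11 (not isolated)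
Conditions: 9-BBN (1.2 equiv), THF, 0 °C to rt; then 3 M NaOH, 30% H2O2, 0 °C
Reagents that add atoms: hydrogen peroxide, OO
Why: anti-Markovnikov hydroboration–oxidation works here because 9-BBN reacts with the terminal alkene far faster than with the trisubstituted olefins or the chlorinated enol ether, giving the primary alcohol at the future C7.

Step 6
Reactants: 12 the primary alcohol
Product: 13 (5R,8E,12E)-5-{[(E)-1,2-dichloroethenyl]oxy}-5,9,13,17-tetramethyloctadeca-8,12,16-trienal
Conditions: Dess–Martin periodinane, NaHCO3, CH2Cl2, 0 °C to rt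
Reagents that add atoms: none
Why: buffered Dess–Martin oxidation stops at the aldehyde and leaves the dichlorovinyl ether and the olefins untouched.

Step 7
Reactants: 13 the aldehyde; 14 isopropenylmagnesium bromide
Product: 15 (3RS,7R,10E,14E)-7-{[(E)-1,2-dichloroethenyl]oxy}-2,7,11,15,19-pentamethylicosa-1,10,14,18-tetraen-3-ol
Conditions: 14 (0.5 M in THF), THF, −78 to 0 °C; aq. NH4Cl
Reagents that add atoms: isopropenylmagnesium bromide 14, C=C(C)[Mg]Br
Why: Grignard 1,2-addition to the aldehyde brings in C5, C6 and the C5 methyl group as the isopropenyl unit; the new carbinol centre forms without control and is removed in step 8.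

Step 8
Reactants: 15 the allylic alcohol
Product: 16 (7R,10E,14E)-7-{[(E)-1,2-dichloroethenyl]oxy}-2,7,11,15,19-pentamethylicosa-1,10,14,18-tetraen-3-one
Conditions: Dess–Martin periodinane, NaHCO3, CH2Cl2, 0 °C
Reagents that add atoms: none
Why: Dess–Martin oxidation of the secondary allylic alcohol gives the isopropenyl ketone and erases the uncontrolled carbinol centre while the ynol ether is still masked.

Step 9
Reactants: 16 the dichlorovinyl enone
Product: 19 (7R,10E,14E)-7-(ethynyloxy)-2,7,11,15,19-pentamethylicosa-1,10,14,18-tetraen-3-one, via lithium enolate 17 (not isolated), via dilithium enolate acetylide 18 (not isolated)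
Conditions: LiHMDS (1.1 equiv), THF, −78 °C; n-BuLi (3.5 equiv), −78 to −45 °C; MeOH, −78 °C; cold pH 7 work-up, concentration below 10 °C
Reagents that add atoms: none
Why: kinetic deprotonation at C4a masks the ketone as its cross-conjugated lithium enolate, which does not add n-BuLi, so dehydrochlorination and chlorine–lithium exchange of the dichlorovinyl ether (the standard conversion to a lithium alkynyl ether) can follow in the same flask and protonation returns the enone with the terminal ynol ether.

Step 10
Reactants: 19 the ynol ether enone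
Product: 21 (7S,10E,14E)-4-diazo-7-(ethynyloxy)-2,7,11,15,19-pentamethylicosa-1,10,14,18-tetraen-3-one, via trifluoroacetyl diketone 20 (not isolated)
Conditions: LiHMDS (1.1 equiv), THF, −78 °C; CF3CO2CH2CF3, −78 °C; cold aq. NH4Cl; then MsN3, Et3N, H2O, MeCN, 0 to 15 °C, dark
Reagents that add atoms: methanesulfonyl azide, CS(=O)(=O)N=[N+]=[N-]
Why: in this detrifluoroacetylative diazo transfer the ketone α-CH2 (C4a), far more acidic than the alkyne C–H, is enolised and trifluoroacetylated, and the activated diketone takes the diazo group from the sulfonyl azide with loss of the trifluoroacetyl group, all at or below room temperature so that the tert-alkyl ynol ether survives.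

Step 11
Reactants: 21 the diazo enone
Product: 25 (2S)-2,5-dimethyl-2-[(3E,7E)-4,8,12-trimethyltrideca-3,7,11-trienyl]chroman-7-ol, via vinylketene 22 (not isolated), via cyclobutenone 23 (not isolated), via dienylketene 24 (not isolated)
Conditions: hν (300 nm, Pyrex), degassed ClCH2CH2Cl (0.005 M), 10 °C; then 80 °C
Reagents that add atoms: none
Why: Proposed new method: irradiation expels N2 from 21 and the isopropenyl group shifts from the carbonyl carbon to C4a (Wolff rearrangement, forming C4a–C5) to give vinylketene 22, whose electrophilic carbonyl carbon C7 bonds to the nucleophilic terminal alkyne carbon C8 while C4a bonds to the oxygen-bearing alkyne carbon C8a, the normal polarity of a ketene–alkoxyalkyne [2+2] cycloaddition. This cycloaddition closes the dihydropyran ring as a six-membered ring in the fused mode across the tether C4–C3–C2–O1 and gives 4-vinylcyclobutenone 23; at 80 °C 23 opens by four-electron electrocyclic cleavage of C4a–C7 to dienylketene 24, in which the endocyclic C4a=C8a bond holds the ketenyl and isopropenyl groups cis, and six-electron electrocyclisation (C6–C7) followed by tautomerisation closes the benzene ring. The closest known reaction is the intermolecular Danheiser benzannulation of photochemically generated vinylketenes with alkoxyalkynes; an intramolecular case through a tert-alkyl ynol ether is without precedent. No stereocentre is formed in the product, the transient ring-fusion centre of 23 is lost on ring opening, and the C2–O1 bond is never broken, so C2 keeps its configuration. The step needs the [2+2] regiochemistry, which is secured by the matched ketene/ynol ether polarity and the tether length, and it needs the cycloaddition to outrun retro-ene loss of the ynol ether and diazo–alkyne dipolar cycloaddition, which is why photolysis is run cold and dilute and heat is applied only after the diazo compound is consumed.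

Step 12
Reactants: 25 the chromanol
Product: 26 (2S)-7-(methoxymethoxy)-2,5-dimethyl-2-[(3E,7E)-4,8,12-trimethyltrideca-3,7,11-trienyl]chromane
Conditions: MOMCl, iPr2NEt, CH2Cl2, 0 °C to rt
Reagents that add atoms: chloromethyl methyl ether, COCCl
Why: O-alkylation of the phenol (Williamson-type) protects O7 as the MOM ether, which is also the second ortho-directing group needed in step 13.

Step 13
Reactants: 26 the MOM ether
Product: 29 (2S)-7-(methoxymethoxy)-2,5-dimethyl-2-[(3E,7E)-4,8,12-trimethyltrideca-3,7,11-trienyl]chroman-8-ol, via aryllithium 27 (not isolated), via aryl boronate 28 (not isolated)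
Conditions: n-BuLi, TMEDA, THF, −20 to 0 °C; B(OMe)3, −78 °C to rt; 30% H2O2, aq. NaOH, 0 °C
Reagents that add atoms: hydrogen peroxide, OO
Why: directed ortho-metalation takes place at C8, the only position flanked by two oxygen directing groups (O1 and the MOM ether), and borylation followed by peroxide oxidation of the arylboronate (aryl shift from boron to oxygen) installs the C8 hydroxyl.

Step 14
Reactants: 29 the mono-MOM catechol
Product: 30 (2S)-2,5-dimethyl-2-[(3E,7E)-4,8,12-trimethyltrideca-3,7,11-trienyl]chromane-7,8-diol (CNP0122319.1)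
Conditions: HCl (from AcCl, 0.2 M), MeOH/THF, 0 °C to rt, argon
Reagents that add atoms: none
Why: acid-catalysed acetal exchange of the aryl MOM ether with methanol frees the catechol under conditions too mild to protonate the isolated trisubstituted olefins, and the inert atmosphere protects the electron-rich catechol.

**Compound list**

1 | (2E,6E,10E)-geranylgeraniol | CC(C)=CCC/C(C)=C/CC/C(C)=C/CC/C(C)=C/CO | starting material
2 | {(2S,3S)-3-methyl-3-[(3E,7E)-4,8,12-trimethyltrideca-3,7,11-trienyl]oxiran-2-yl}methanol | CC(C)=CCC/C(C)=C/CC/C(C)=C/CC[C@@](O1)(C)[C@@H]1CO | intermediate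
3 | (2R,3S)-2-(iodomethyl)-3-methyl-3-[(3E,7E)-4,8,12-trimethyltrideca-3,7,11-trienyl]oxirane | CC(C)=CCC/C(C)=C/CC/C(C)=C/CC[C@@](O1)(C)[C@@H]1CI | intermediate
4 | (3S,6E,10E)-3,7,11,15-tetramethylhexadeca-1,6,10,14-tetraen-3-ol [(S)-geranyllinalool] | CC(C)=CCC/C(C)=C/CC/C(C)=C/CC[C@@](O)(C)C=C | intermediate
5 | vinyl bromide | C=CBr | starting material
6 | 9-[(3R,6E,10E)-3-hydroxy-3,7,11,15-tetramethylhexadeca-6,10,14-trienyl]-9-borabicyclo[3.3.1]nonane (drawn with the hydroxyl free) | CC(C)=CCC/C(C)=C/CC/C(C)=C/CC[C@@](O)(C)CCB1C2CCCC1CCC2 | intermediate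
7 | (5R,8E,12E)-5,9,13,17-tetramethyloctadeca-1,8,12,16-tetraen-5-ol | CC(C)=CCC/C(C)=C/CC/C(C)=C/CC[C@@](O)(C)CCC=C | intermediate
8 | trichloroethylene | ClC=C(Cl)Cl | starting material
9 | potassium (5R,8E,12E)-5,9,13,17-tetramethyloctadeca-1,8,12,16-tetraen-5-olate | CC(C)=CCC/C(C)=C/CC/C(C)=C/CC[C@@](O[K])(C)CCC=C | intermediate
10 | (5R,8E,12E)-5-{[(E)-1,2-dichloroethenyl]oxy}-5,9,13,17-tetramethyloctadeca-1,8,12,16-tetraene | CC(C)=CCC/C(C)=C/CC/C(C)=C/CC[C@@](O/C(Cl)=C\Cl)(C)CCC=C | intermediate
11 | 9-[(5R,8E,12E)-5-{[(E)-1,2-dichloroethenyl]oxy}-5,9,13,17-tetramethyloctadeca-8,12,16-trienyl]-9-borabicyclo[3.3.1]nonane | CC(C)=CCC/C(C)=C/CC/C(C)=C/CC[C@@](O/C(Cl)=C\Cl)(C)CCCCB1C2CCCC1CCC2 | intermediate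
12 | (5R,8E,12E)-5-{[(E)-1,2-dichloroethenyl]oxy}-5,9,13,17-tetramethyloctadeca-8,12,16-trien-1-ol | CC(C)=CCC/C(C)=C/CC/C(C)=C/CC[C@@](O/C(Cl)=C\Cl)(C)CCCCO | intermediate
13 | (5R,8E,12E)-5-{[(E)-1,2-dichloroethenyl]oxy}-5,9,13,17-tetramethyloctadeca-8,12,16-trienal | CC(C)=CCC/C(C)=C/CC/C(C)=C/CC[C@@](O/C(Cl)=C\Cl)(C)CCCC=O | intermediate
14 | isopropenylmagnesium bromide | C=C(C)[Mg]Br | starting material
15 | (3RS,7R,10E,14E)-7-{[(E)-1,2-dichloroethenyl]oxy}-2,7,11,15,19-pentamethylicosa-1,10,14,18-tetraen-3-ol | CC(C)=CCC/C(C)=C/CC/C(C)=C/CC[C@@](O/C(Cl)=C\Cl)(C)CCCC(O)C(C)=C | intermediate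
16 | (7R,10E,14E)-7-{[(E)-1,2-dichloroethenyl]oxy}-2,7,11,15,19-pentamethylicosa-1,10,14,18-tetraen-3-one | CC(C)=CCC/C(C)=C/CC/C(C)=C/CC[C@@](O/C(Cl)=C\Cl)(C)CCCC(=O)C(C)=C | intermediate
17 | lithium enolate of 16 (C3–O–Li, C3=C4 double bond) | CC(C)=CCC/C(C)=C/CC/C(C)=C/CC[C@@](O/C(Cl)=C\Cl)(C)CCC=C(O[Li])C(C)=C | intermediate
18 | lithium enolate of 19 carrying lithium at the alkyne terminus | CC(C)=CCC/C(C)=C/CC/C(C)=C/CC[C@@](OC#C[Li])(C)CCC=C(O[Li])C(C)=C | intermediate
19 | (7R,10E,14E)-7-(ethynyloxy)-2,7,11,15,19-pentamethylicosa-1,10,14,18-tetraen-3-one | CC(C)=CCC/C(C)=C/CC/C(C)=C/CC[C@@](OC#C)(C)CCCC(=O)C(C)=C | intermediate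
20 | (4RS,7S,10E,14E)-7-(ethynyloxy)-2,7,11,15,19-pentamethyl-4-(trifluoroacetyl)icosa-1,10,14,18-tetraen-3-one (largely enolised) | CC(C)=CCC/C(C)=C/CC/C(C)=C/CC[C@@](OC#C)(C)CCC(C(=O)C(F)(F)F)C(=O)C(C)=C | intermediate
21 | (7S,10E,14E)-4-diazo-7-(ethynyloxy)-2,7,11,15,19-pentamethylicosa-1,10,14,18-tetraen-3-one | CC(C)=CCC/C(C)=C/CC/C(C)=C/CC[C@@](OC#C)(C)CCC(=[N+]=[N-])C(=O)C(C)=C | intermediate
22 | (5S,8E,12E)-5-(ethynyloxy)-5,9,13,17-tetramethyl-2-(prop-1-en-2-yl)octadeca-1,8,12,16-tetraen-1-one (vinylketene) | CC(C)=CCC/C(C)=C/CC/C(C)=C/CC[C@@](OC#C)(C)CCC(=C=O)C(C)=C | intermediate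
23 | (3S)-3-methyl-6-(prop-1-en-2-yl)-3-[(3E,7E)-4,8,12-trimethyltrideca-3,7,11-trienyl]-2-oxabicyclo[4.2.0]oct-1(8)-en-7-one (both C6 epimers) | CC(C)=CCC/C(C)=C/CC/C(C)=C/CC[C@@]1(C)CCC2(C(C)=C)C(=O)C=C2O1 | intermediate
24 | 2-{(2S)-2-methyl-5-(prop-1-en-2-yl)-2-[(3E,7E)-4,8,12-trimethyltrideca-3,7,11-trienyl]-3,4-dihydro-2H-pyran-6-yl}ethen-1-one (dienylketene) | CC(C)=CCC/C(C)=C/CC/C(C)=C/CC[C@@]1(C)CCC(C(C)=C)=C(C=C=O)O1 | intermediate
25 | (2S)-2,5-dimethyl-2-[(3E,7E)-4,8,12-trimethyltrideca-3,7,11-trienyl]chroman-7-ol | CC(C)=CCC/C(C)=C/CC/C(C)=C/CC[C@@]1(C)CCc2c(C)cc(O)cc2O1 | intermediate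
26 | (2S)-7-(methoxymethoxy)-2,5-dimethyl-2-[(3E,7E)-4,8,12-trimethyltrideca-3,7,11-trienyl]chromane | CC(C)=CCC/C(C)=C/CC/C(C)=C/CC[C@@]1(C)CCc2c(C)cc(OCOC)cc2O1 | intermediate
27 | 8-lithio derivative of 26 | CC(C)=CCC/C(C)=C/CC/C(C)=C/CC[C@@]1(C)CCc2c(C)cc(OCOC)c([Li])c2O1 | intermediate
28 | dimethyl {(2S)-7-(methoxymethoxy)-2,5-dimethyl-2-[(3E,7E)-4,8,12-trimethyltrideca-3,7,11-trienyl]chroman-8-yl}boronate | CC(C)=CCC/C(C)=C/CC/C(C)=C/CC[C@@]1(C)CCc2c(C)cc(OCOC)c(B(OC)OC)c2O1 | intermediate
29 | (2S)-7-(methoxymethoxy)-2,5-dimethyl-2-[(3E,7E)-4,8,12-trimethyltrideca-3,7,11-trienyl]chroman-8-ol | CC(C)=CCC/C(C)=C/CC/C(C)=C/CC[C@@]1(C)CCc2c(C)cc(OCOC)c(O)c2O1 | intermediate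
30 | (2S)-2,5-dimethyl-2-[(3E,7E)-4,8,12-trimethyltrideca-3,7,11-trienyl]chromane-7,8-diol | CC(C)=CCC/C(C)=C/CC/C(C)=C/CC[C@@]1(C)CCc2c(C)cc(O)c(O)c2O1 | target

**Totals**

Total step count: 14. Longest linear sequence: 14 steps (from 1 to 30).

**Steps most likely to fail**

Step 11. The photogenerated vinylketene may not be captured by the tethered ynol ether: the tert-alkyl ynol ether can fragment by retro-ene loss, the ketene can dimerise, the diazo group can add to the alkyne before photolysis, or the fused cyclobutenone can resist ring opening. The fallback uses known chemistry and builds the chroman on a preformed arene. It sets out from 4. Commercial 3-bromo-5-methylphenol would be iodinated para to the hydroxyl (N-iodosuccinimide, TsOH cat., MeCN) to 3-bromo-4-iodo-5-methylphenol F1 and protected (MOMCl, iPr2NEt) as 1-bromo-2-iodo-5-(methoxymethoxy)-3-methylbenzene F2. Hydroboration of 4 with 9-BBN gives borane 6 as in step 3, and B-alkyl Suzuki–Miyaura coupling with F2 at the carbon–iodine bond (Pd(dppf)Cl2, aq. K3PO4, DMF, 50 °C) should give (3S,6E,10E)-1-[2-bromo-4-(methoxymethoxy)-6-methylphenyl]-3,7,11,15-tetramethylhexadeca-6,10,14-trien-3-ol F3. Palladium-catalysed intramolecular aryl etherification of the tertiary alcohol with the aryl bromide (Buchwald–Hartwig-type C–O coupling; Pd(OAc)2, 2-(di-tert-butylphosphino)-1,1'-binaphthyl, Cs2CO3, toluene, 80 °C) closes the pyran ring with retention at C2, because the carbinol C–O bond is not broken. The fallback comes back to the route at 26, and steps 13 and 14 follow unchanged.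

Step 10. Enolate trifluoroacetylation in the presence of the terminal ynol ether may be accompanied by metalation and acylation at the alkyne terminus, or the acidic trifluoroacetyl diketone may add across the ynol ether. The fallback moves the acylation ahead of the unveiling. It sets out from 16: LiHMDS then CF3CO2CH2CF3 at −78 °C gives (4RS,7S,10E,14E)-7-{[(E)-1,2-dichloroethenyl]oxy}-2,7,11,15,19-pentamethyl-4-(trifluoroacetyl)icosa-1,10,14,18-tetraen-3-one F4. F4 is converted to its lithium diketonate (LiHMDS) and treated with n-BuLi (−78 to −45 °C) to unveil the alkynyl ether; one equivalent of methanol at −78 °C protonates only the acetylide. The fallback comes back to the route at 20, held as its lithium salt, which is treated directly with MsN3 in MeCN to give 21. The strong-base acylation then never meets the free ynol ether, and 19 is bypassed.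

Step 9. Enolisation may be incomplete, so that n-BuLi adds to the ketone, or the enolate and the regenerated isopropenyl ketone may condense (aldol or Michael) during the quench. The fallback unveils the ynol ether before the ketone exists. It sets out from 15: n-BuLi (3.3 equiv, THF, −78 to −45 °C; MeOH) acts on the alkoxide to give (3RS,7R,10E,14E)-7-(ethynyloxy)-2,7,11,15,19-pentamethylicosa-1,10,14,18-tetraen-3-ol F5. Oxidation of the allylic alcohol with Dess–Martin periodinane buffered with pyridine (CH2Cl2, 0 °C, short contact) comes back to the route at 19.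

**Further compounds**

F1 | step 11 | 3-bromo-4-iodo-5-methylphenol | Cc1cc(O)cc(Br)c1I
F2 | step 11 | 1-bromo-2-iodo-5-(methoxymethoxy)-3-methylbenzene | COCOc1cc(C)c(I)c(Br)c1
F3 | step 11 | (3S,6E,10E)-1-[2-bromo-4-(methoxymethoxy)-6-methylphenyl]-3,7,11,15-tetramethylhexadeca-6,10,14-trien-3-ol | CC(C)=CCC/C(C)=C/CC/C(C)=C/CC[C@@](O)(C)CCc1c(C)cc(OCOC)cc1Br
F4 | step 10 | (4RS,7S,10E,14E)-7-{[(E)-1,2-dichloroethenyl]oxy}-2,7,11,15,19-pentamethyl-4-(trifluoroacetyl)icosa-1,10,14,18-tetraen-3-one | CC(C)=CCC/C(C)=C/CC/C(C)=C/CC[C@@](O/C(Cl)=C\Cl)(C)CCC(C(=O)C(F)(F)F)C(=O)C(C)=C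
F5 | step 9 | (3RS,7R,10E,14E)-7-(ethynyloxy)-2,7,11,15,19-pentamethylicosa-1,10,14,18-tetraen-3-ol | CC(C)=CCC/C(C)=C/CC/C(C)=C/CC[C@@](OC#C)(C)CCCC(O)C(C)=C
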